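**Plan**

- Retrosynthesis: the angelate C3–O bond and the C12 methyl ester are cut last. The C6=C7 enone is traced back to a saturated C7 allyl β-keto ester, a helper group that is removed by Tsuji decarboxylation–dehydrogenation.
- Ring B is then cut at C5–C6 and C7–C8 into a (2-methylidenecyclohexyl)acetaldehyde (ring A with C8, C9, C14) and a Roche-ester-derived 2-substituted allyl acrylate (C6, C7, C11–C13). The aldehyde is cut at C10–C9 (Johnson–Claisen) and goes back to 2-methylcyclohex-2-enone.
- Enabling feature: C5 is a methyl-bearing quaternary ring-fusion carbon standing 1,4 to the C8 ketone of ring B (C5–C10–C9–C8). It is therefore the Markovnikov carbon of an exocyclic C5=C14 methylene, and its tertiary radical and a C8 aldehyde can be bridged by a two-carbon acceptor C6=C7.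
- Forward: ring A first (8 steps), acceptor in parallel (4 steps), ring B by one radical–polar crossover annulation, then enone, carboxyl group and the two esters.
- Stereochemistry: C3 by CBS catalysis; C4 (hydroboration anti to OTBS), C10 (Claisen anti to the C3/C4 substituents) and C5 (axial radical addition anti to the C4 methyl) are relayed from it by the ring; C11 comes from (S)-Roche ester.

Key step: step 13

Remark on the chemistry: atom numbers follow the eremophilane skeleton of the target (decalin C1–C10; O on C3; methyls C15 on C4 and C14 on C5; ketone C8; C6=C7; side chain C11(C13)–C12 on C7). The SMILES is read as the cis-fused (3S,4R,5R,10R,11R) isomer with a (Z)-2-methylbut-2-enoate (angelate). TBS = tert-butyldimethylsilyl.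

**Route**

Step 1
Reactants: 1 2-methylcyclohex-2-en-1-one
Product: 2 (S)-2-methylcyclohex-2-en-1-ol
Conditions: (R)-Me-CBS (10 mol%), BH3·SMe2, THF, −20 °C; MeOH quench
Reagents that add atoms: none
Why: Corey–Bakshi–Shibata reduction; the (R)-oxazaborolidine binds the ketone with the alkenyl flank as the large group and should deliver hydride to the face that gives the (S)-carbinol, the only ring-A stereocentre set by catalysis (C3).

Step 2
Reactants: 2 (S)-2-methylcyclohex-2-en-1-ol
Product: 3 tert-butyldimethyl{[(1S)-2-methylcyclohex-2-en-1-yl]oxy}silane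
Conditions: TBSCl, imidazole, DMF, rt
Reagents that add atoms: tert-butyldimethylsilyl chloride CC(C)(C)[Si](C)(C)Cl
Why: routine silylation of a secondary allylic alcohol; the bulky silyl ether then shields one ring face in the next steps.

Step 3
Reactants: 3 tert-butyldimethyl{[(1S)-2-methylcyclohex-2-en-1-yl]oxy}silane
Product: 5 (1S,2R,3S)-3-[(tert-butyldimethylsilyl)oxy]-2-methylcyclohexan-1-ol, via alkylborane 4 (not isolated)
Conditions: BH3·THF, THF, 0 °C → rt; then NaOH, H2O2, 0 °C
Reagents that add atoms: hydrogen peroxide OO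
Why: hydroboration–oxidation; boron goes to the less substituted C5 and the syn H/B addition should occur on the face anti to the allylic OTBS group, which puts the C4 methyl cis to the C3 oxygen.

Step 4
Reactants: 5 (1S,2R,3S)-3-[(tert-butyldimethylsilyl)oxy]-2-methylcyclohexan-1-ol
Product: 6 (2S,3S)-3-[(tert-butyldimethylsilyl)oxy]-2-methylcyclohexan-1-one
Conditions: Dess–Martin periodinane, CH2Cl2, 0 °C → rt
Reagents that add atoms: none
Why: Dess–Martin oxidation under non-basic conditions, so the epimerisable C4 centre and the β-silyloxy group should stay untouched.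

Step 5
Reactants: 6 (2S,3S)-3-[(tert-butyldimethylsilyl)oxy]-2-methylcyclohexan-1-one
Product: 8 (5S,6S)-5-[(tert-butyldimethylsilyl)oxy]-6-methylcyclohex-1-en-1-yl trifluoromethanesulfonate, via potassium enolate 7 (not isolated)
Conditions: KHMDS, THF, −78 °C; then PhNTf2, −78 → 0 °C
Reagents that add atoms: N-phenylbis(trifluoromethanesulfonimide) O=S(=O)(N(c1ccccc1)S(=O)(=O)C(F)(F)F)C(F)(F)F
Why: kinetic deprotonation at the unhindered C10 methylene (not at the tertiary C4–H, so no epimerisation and no β-elimination of silanolate) followed by O-triflation of the enolate.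

Step 6
Reactants: 8 (5S,6S)-5-[(tert-butyldimethylsilyl)oxy]-6-methylcyclohex-1-en-1-yl trifluoromethanesulfonate
Product: 9 [(5S,6R)-5-[(tert-butyldimethylsilyl)oxy]-6-methylcyclohex-1-en-1-yl]methanol
Conditions: Bu3SnCH2OH, Pd(PPh3)4 (5 mol%), LiCl, 1,4-dioxane, 100 °C
Reagents that add atoms: (tributylstannyl)methanol OC[Sn](CCCC)(CCCC)CCCC
Why: Stille coupling of an alkenyl triflate with the hydroxymethylstannane installs C14 as the allylic alcohol in one step without touching C4.

Step 7
Reactants: 9 [(5S,6R)-5-[(tert-butyldimethylsilyl)oxy]-6-methylcyclohex-1-en-1-yl]methanol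
Product: 11 ethyl 2-[(1R,3R,4S)-4-[(tert-butyldimethylsilyl)oxy]-3-methyl-2-methylidenecyclohexyl]acetate, via ketene acetal 10 (not isolated)
Conditions: MeC(OEt)3 (excess), EtCO2H (cat.), 140 °C, EtOH distilled off
Reagents that add atoms: triethyl orthoacetate CCOC(C)(OCC)OCC
Why: Johnson–Claisen rearrangement; the ketene acetal formed in situ should deliver the acetate carbon C9 suprafacially to C10 on the ring face anti to the C4 methyl and C3 silyloxy groups, and the [3,3] shift moves the double bond into the exocyclic C5=C14 position.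

Step 8
Reactants: 11 ethyl 2-[(1R,3R,4S)-4-[(tert-butyldimethylsilyl)oxy]-3-methyl-2-methylidenecyclohexyl]acetate
Product: 12 2-[(1R,3R,4S)-4-[(tert-butyldimethylsilyl)oxy]-3-methyl-2-methylidenecyclohexyl]acetaldehyde
Conditions: DIBAL-H (1.05 equiv), CH2Cl2, −78 °C; Rochelle salt work-up
Reagents that add atoms: none
Why: partial ester reduction with DIBAL-H at low temperature stops at the aluminium hemiacetal, which releases the aldehyde (C8) on work-up.

Step 9
Reactants: 13 methyl (S)-3-hydroxy-2-methylpropanoate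
Product: 14 methyl (S)-3-[(tert-butyldimethylsilyl)oxy]-2-methylpropanoate
Conditions: TBSCl, imidazole, CH2Cl2, rt
Reagents that add atoms: tert-butyldimethylsilyl chloride CC(C)(C)[Si](C)(C)Cl
Why: routine silylation of the primary alcohol of the chiral-pool ester that supplies C11, C12 and C13.

Step 10
Reactants: 14 methyl (S)-3-[(tert-butyldimethylsilyl)oxy]-2-methylpropanoate
Product: 15 (S)-3-[(tert-butyldimethylsilyl)oxy]-2-methylpropanal
Conditions: DIBAL-H (1.1 equiv), CH2Cl2, −78 °C; Rochelle salt work-up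
Reagents that add atoms: none
Why: low-temperature DIBAL-H reduction of the ester to the aldehyde, which is used at once so that the α-stereocentre is not lost.

Step 11
Reactants: 15 (S)-3-[(tert-butyldimethylsilyl)oxy]-2-methylpropanal
Product: 16 (R)-tert-butyldimethyl[(2-methylbut-3-yn-1-yl)oxy]silane
Conditions: dimethyl (1-diazo-2-oxopropyl)phosphonate, K2CO3, MeOH, 0 °C → rt
Reagents that add atoms: dimethyl (1-diazo-2-oxopropyl)phosphonate COP(=O)(OC)C(=[N+]=[N-])C(C)=O
Why: Ohira–Bestmann (Seyferth–Gilbert) homologation converts the aldehyde into the terminal alkyne (C7≡C6) under conditions mild enough for an α-branched aldehyde; the descriptor changes from S to R only through priorities.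

Step 12
Reactants: 16 (R)-tert-butyldimethyl[(2-methylbut-3-yn-1-yl)oxy]silane
Product: 18 prop-2-en-1-yl (3R)-4-[(tert-butyldimethylsilyl)oxy]-3-methyl-2-methylidenebutanoate, via vinylalane 17 (not isolated)
Conditions: Ni(dppp)Cl2 (3 mol%), DIBAL-H, THF, 0 → 22 °C; then ClCO2CH2CH=CH2, 0 °C → rt
Reagents that add atoms: allyl chloroformate C=CCOC(Cl)=O
Why: nickel-catalysed α-selective (Markovnikov) hydroalumination of the terminal alkyne puts aluminium on the internal carbon C7, and acylation of the alkenylalane with the chloroformate gives the 2-substituted acrylate without any base that could touch C11.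

Step 13
Reactants: 12 2-[(1R,3R,4S)-4-[(tert-butyldimethylsilyl)oxy]-3-methyl-2-methylidenecyclohexyl]acetaldehyde; 18 prop-2-en-1-yl (3R)-4-[(tert-butyldimethylsilyl)oxy]-3-methyl-2-methylidenebutanoate (2.5 equiv)
Product: 20 allyl 8-hydroxy-3,12-bis(TBS-oxy)-cis-eremophilane-7-carboxylate (C3, C4, C5, C10, C11 as in 26; epimers at C7 and C8), via ester enolate 19 (not isolated)
Conditions: Fe(acac)3 (30 mol%), PhSiH3, (CH2OH)2, 1,2-dichloroethane, 0 °C → rt
Reagents that add atoms: none
Why: An iron hydride formed from Fe(acac)3 and PhSiH3 transfers a hydrogen atom to the exocyclic methylene of 12, which creates the C14 methyl and a tertiary C5 radical; this adds to the CH2 terminus of acrylate 18 (C5–C6), Fe(II) reduces the α-ester radical to iron enolate 19 (drawn as the free enolate), and 19 adds to the pendant C8 aldehyde (C7–C8). The closest known reaction type is the HAT-initiated radical–polar crossover annulation (Giese addition followed by intramolecular aldol) of a carbonyl-bearing alkene with an unsaturated carbonyl acceptor, a relative of the Mukaiyama-type reductive aldol reaction. Ring B is closed by a 6-(enolexo)-exo-trig aldol after the intermolecular C5–C6 bond has formed. C5 is controlled by the ring: in the chair with axial C4 methyl and equatorial C3-OTBS and C10 side chain the acrylate should approach axially on the face anti to the C4 methyl, which places C6 cis to C9 (cis-decalin) and C14 cis to C15, while C7 and C8 form as mixtures that steps 14 and 15 erase. The step needs chemoselective hydrogen-atom transfer to the electron-rich 1,1-disubstituted alkene over the electron-poor acrylate and the monosubstituted allyl alkene, and aldol capture of the enolate faster than its protonation; the excess of 18, the largely aprotic medium and the six-membered closure onto an aldehyde should secure both.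

Step 14
Reactants: 20 allyl 8-hydroxy-3,12-bis(TBS-oxy)-cis-eremophilane-7-carboxylate
Product: 21 allyl 8-oxo-3,12-bis(TBS-oxy)-cis-eremophilane-7-carboxylate (C3, C4, C5, C10, C11 as in 26; epimers at C7)
Conditions: Dess–Martin periodinane, CH2Cl2, rt
Reagents that add atoms: none
Why: Dess–Martin oxidation of the hindered secondary alcohol; the β-keto ester has no hydrogen on C7, so it can neither enolise toward C7 nor epimerise C11 under these neutral conditions, and both C8 epimers converge.

Step 15
Reactants: 21 allyl 8-oxo-3,12-bis(TBS-oxy)-cis-eremophilane-7-carboxylate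
Product: 22 (4aR,5R,6S,8aR)-6-[(tert-butyldimethylsilyl)oxy]-3-{(2R)-1-[(tert-butyldimethylsilyl)oxy]propan-2-yl}-4a,5-dimethyl-4a,5,6,7,8,8a-hexahydronaphthalen-2(1H)-one
Conditions: Pd(OAc)2 (10 mol%), dppe (10 mol%), MeCN, 80 °C
Reagents that add atoms: none
Why: Tsuji decarboxylation–dehydrogenation; Pd(0) ionises the allyl ester, loss of CO2 gives the palladium enolate at C7/C8, and β-hydride elimination from the ring methylene C6 should give the conjugated C6=C7 enone and propene, so the helper ester leaves and the unsaturation enters in one step.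

Step 16
Reactants: 22 (4aR,5R,6S,8aR)-6-[(tert-butyldimethylsilyl)oxy]-3-{(2R)-1-[(tert-butyldimethylsilyl)oxy]propan-2-yl}-4a,5-dimethyl-4a,5,6,7,8,8a-hexahydronaphthalen-2(1H)-one
Product: 23 (4aR,5R,6S,8aR)-6-hydroxy-3-[(2R)-1-hydroxypropan-2-yl]-4a,5-dimethyl-4a,5,6,7,8,8a-hexahydronaphthalen-2(1H)-one
Conditions: HF·pyridine, pyridine, THF, 0 °C → rt
Reagents that add atoms: none
Why: fluoride-mediated cleavage of both silyl ethers under buffered, weakly acidic conditions that should not enolise the enone or affect C11.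

Step 17
Reactants: 23 (4aR,5R,6S,8aR)-6-hydroxy-3-[(2R)-1-hydroxypropan-2-yl]-4a,5-dimethyl-4a,5,6,7,8,8a-hexahydronaphthalen-2(1H)-one
Product: 24 (2R)-2-[(4aR,7S,8R,8aR)-7-hydroxy-8,8a-dimethyl-3-oxo-3,4,4a,5,6,7,8,8a-octahydronaphthalen-2-yl]propanoic acid
Conditions: TEMPO (20 mol%), PhI(OAc)2 (2.2 equiv), MeCN/H2O 1:1, 0 °C → rt
Reagents that add atoms: water O
Why: oxoammonium (TEMPO) oxidation is selective for the primary alcohol over the hindered secondary C3 alcohol, and the aldehyde hydrate is oxidised on to the acid under near-neutral conditions, so the C11 centre should pass through the aldehyde stage without enolisation.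

Step 18
Reactants: 24 (2R)-2-[(4aR,7S,8R,8aR)-7-hydroxy-8,8a-dimethyl-3-oxo-3,4,4a,5,6,7,8,8a-octahydronaphthalen-2-yl]propanoic acid
Product: 25 methyl (2R)-2-[(4aR,7S,8R,8aR)-7-hydroxy-8,8a-dimethyl-3-oxo-3,4,4a,5,6,7,8,8a-octahydronaphthalen-2-yl]propanoate
Conditions: TMSCHN2, toluene/MeOH 4:1, 0 °C
Reagents that add atoms: (trimethylsilyl)diazomethane C[Si](C)(C)C=[N+]=[N-]
Why: base-free methyl esterification of the carboxylic acid with the diazoalkane, selective over the secondary alcohol and harmless to C11.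

Step 19
Reactants: 25 methyl (2R)-2-[(4aR,7S,8R,8aR)-7-hydroxy-8,8a-dimethyl-3-oxo-3,4,4a,5,6,7,8,8a-octahydronaphthalen-2-yl]propanoate
Product: 26 methyl (2R)-2-[(4aR,7S,8R,8aR)-8,8a-dimethyl-7-{[(2Z)-2-methylbut-2-enoyl]oxy}-3-oxo-3,4,4a,5,6,7,8,8a-octahydronaphthalen-2-yl]propanoate
Conditions: angelic acid, 2,4,6-trichlorobenzoyl chloride, Et3N, toluene, rt; then 25, 80 °C
Reagents that add atoms: angelic acid C/C=C(/C)C(=O)O
Why: Yamaguchi-type esterification; the mixed anhydride of angelic acid acylates the C3 alcohol without DMAP, which should keep the (Z)-alkene from isomerising to the tiglate and leave C11 untouched by the weak amine base.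

**Compound list**

1 | 2-methylcyclohex-2-en-1-one | CC1=CCCCC1=O | starting material
2 | (S)-2-methylcyclohex-2-en-1-ol | O[C@H]1CCCC=C1C | intermediate
3 | tert-butyldimethyl{[(1S)-2-methylcyclohex-2-en-1-yl]oxy}silane | CC(C)(C)[Si](C)(C)O[C@H]1CCCC=C1C | intermediate
4 | alkylborane from 3 (drawn as RBH2; boron on C5 trans to the C4 methyl) | CC(C)(C)[Si](C)(C)O[C@H]1CCC[C@H](B)[C@H]1C | intermediate
5 | (1S,2R,3S)-3-[(tert-butyldimethylsilyl)oxy]-2-methylcyclohexan-1-ol | CC(C)(C)[Si](C)(C)O[C@H]1CCC[C@H](O)[C@H]1C | intermediate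
6 | (2S,3S)-3-[(tert-butyldimethylsilyl)oxy]-2-methylcyclohexan-1-one | CC(C)(C)[Si](C)(C)O[C@H]1CCCC(=O)[C@H]1C | intermediate
7 | potassium enolate of 6 (C5=C10) | CC(C)(C)[Si](C)(C)O[C@H]1CCC=C([O-])[C@H]1C.[K+] | intermediate
8 | (5S,6S)-5-[(tert-butyldimethylsilyl)oxy]-6-methylcyclohex-1-en-1-yl trifluoromethanesulfonate | CC(C)(C)[Si](C)(C)O[C@H]1CCC=C(OS(=O)(=O)C(F)(F)F)[C@H]1C | intermediate
9 | [(5S,6R)-5-[(tert-butyldimethylsilyl)oxy]-6-methylcyclohex-1-en-1-yl]methanol | CC(C)(C)[Si](C)(C)O[C@H]1CCC=C(CO)[C@H]1C | intermediate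
10 | mixed ketene acetal of 9 (1-ethoxyvinyl ether) | CC(C)(C)[Si](C)(C)O[C@H]1CCC=C(COC(=C)OCC)[C@H]1C | intermediate
11 | ethyl 2-[(1R,3R,4S)-4-[(tert-butyldimethylsilyl)oxy]-3-methyl-2-methylidenecyclohexyl]acetate | CC(C)(C)[Si](C)(C)O[C@H]1CC[C@H](CC(=O)OCC)C(=C)[C@H]1C | intermediate
12 | 2-[(1R,3R,4S)-4-[(tert-butyldimethylsilyl)oxy]-3-methyl-2-methylidenecyclohexyl]acetaldehyde | CC(C)(C)[Si](C)(C)O[C@H]1CC[C@H](CC=O)C(=C)[C@H]1C | intermediate
13 | methyl (S)-3-hydroxy-2-methylpropanoate ((S)-Roche ester) | COC(=O)[C@@H](C)CO | starting material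
14 | methyl (S)-3-[(tert-butyldimethylsilyl)oxy]-2-methylpropanoate | COC(=O)[C@@H](C)CO[Si](C)(C)C(C)(C)C | intermediate
15 | (S)-3-[(tert-butyldimethylsilyl)oxy]-2-methylpropanal | O=C[C@@H](C)CO[Si](C)(C)C(C)(C)C | intermediate
16 | (R)-tert-butyldimethyl[(2-methylbut-3-yn-1-yl)oxy]silane | C#C[C@@H](C)CO[Si](C)(C)C(C)(C)C | intermediate
17 | diisobutyl{(3S)-4-[(tert-butyldimethylsilyl)oxy]-3-methylbut-1-en-2-yl}aluminium | C=C([Al](CC(C)C)CC(C)C)[C@@H](C)CO[Si](C)(C)C(C)(C)C | intermediate
18 | prop-2-en-1-yl (3R)-4-[(tert-butyldimethylsilyl)oxy]-3-methyl-2-methylidenebutanoate | C=C(C(=O)OCC=C)[C@@H](C)CO[Si](C)(C)C(C)(C)C | intermediate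
19 | ester enolate after the C5–C6 bond (iron counter-ion not drawn; C5 quaternary, aldehyde still free) | CC(C)(C)[Si](C)(C)O[C@H]1CC[C@H](CC=O)[C@](C)(CC(=C([O-])OCC=C)[C@@H](C)CO[Si](C)(C)C(C)(C)C)[C@H]1C | intermediate
20 | allyl 8-hydroxy-3,12-bis(TBS-oxy)-cis-eremophilane-7-carboxylate (epimers at C7, C8) | CC(C)(C)[Si](C)(C)O[C@H]1CC[C@@H]2CC(O)C(C(=O)OCC=C)([C@@H](C)CO[Si](C)(C)C(C)(C)C)C[C@]2(C)[C@H]1C | intermediate
21 | allyl 8-oxo-3,12-bis(TBS-oxy)-cis-eremophilane-7-carboxylate (epimers at C7) | CC(C)(C)[Si](C)(C)O[C@H]1CC[C@@H]2CC(=O)C(C(=O)OCC=C)([C@@H](C)CO[Si](C)(C)C(C)(C)C)C[C@]2(C)[C@H]1C | intermediate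
22 | (4aR,5R,6S,8aR)-6-[(tert-butyldimethylsilyl)oxy]-3-{(2R)-1-[(tert-butyldimethylsilyl)oxy]propan-2-yl}-4a,5-dimethyl-4a,5,6,7,8,8a-hexahydronaphthalen-2(1H)-one | CC(C)(C)[Si](C)(C)O[C@H]1CC[C@@H]2CC(=O)C([C@@H](C)CO[Si](C)(C)C(C)(C)C)=C[C@]2(C)[C@H]1C | intermediate
23 | (4aR,5R,6S,8aR)-6-hydroxy-3-[(2R)-1-hydroxypropan-2-yl]-4a,5-dimethyl-4a,5,6,7,8,8a-hexahydronaphthalen-2(1H)-one | O[C@H]1CC[C@@H]2CC(=O)C([C@@H](C)CO)=C[C@]2(C)[C@H]1C | intermediate
24 | (2R)-2-[(4aR,7S,8R,8aR)-7-hydroxy-8,8a-dimethyl-3-oxo-3,4,4a,5,6,7,8,8a-octahydronaphthalen-2-yl]propanoic acid | O[C@H]1CC[C@@H]2CC(=O)C([C@@H](C)C(=O)O)=C[C@]2(C)[C@H]1C | intermediate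
25 | methyl (2R)-2-[(4aR,7S,8R,8aR)-7-hydroxy-8,8a-dimethyl-3-oxo-3,4,4a,5,6,7,8,8a-octahydronaphthalen-2-yl]propanoate | O[C@H]1CC[C@@H]2CC(=O)C([C@@H](C)C(=O)OC)=C[C@]2(C)[C@H]1C | intermediate
26 | methyl (2R)-2-[(4aR,7S,8R,8aR)-8,8a-dimethyl-7-{[(2Z)-2-methylbut-2-enoyl]oxy}-3-oxo-3,4,4a,5,6,7,8,8a-octahydronaphthalen-2-yl]propanoate (CNP0323033.1) | C/C=C(/C)C(=O)O[C@H]1CC[C@@H]2CC(=O)C([C@@H](C)C(=O)OC)=C[C@]2(C)[C@H]1C | target

**Step count and risks**

Total step count: 19. Longest linear sequence: 15 steps (steps 1–8 and 13–19); steps 9–12 form the second branch.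

Steps most likely to fail:

1. Step 13. The radical addition at C5 may show poor facial selectivity, enolate 19 may be protonated before the aldol closure, and hydrogen-atom transfer may go to the acrylate or an allyl group instead. The fallback sets out from 12 and 16 and makes the two bonds one after the other. Vinylalane 17 (from 16 as in step 12) would be added to the aldehyde of 12 (THF, −78 → 0 °C) to give allylic alcohol F1. Dess–Martin oxidation would give the α-substituted vinyl ketone F2. Fe(acac)3/PhSiH3 in EtOH would then form the C5 radical, which cyclises 6-endo-trig onto the enone CH2 (C5–C6, now intramolecular) and after protonation gives the saturated cis-decalone F3. The more substituted trimethylsilyl enol ether F4 (TMSOTf, Et3N, CH2Cl2) and Saegusa–Ito oxidation (Pd(OAc)2, MeCN) would come back to the route at 22.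

2. Step 15. β-Hydride elimination of the palladium enolate may go toward the side chain (exocyclic alkene, loss of C11), or decarboxylative allylation may outrun dehydrogenation. The fallback sets out from 21. Pd(PPh3)4 with morpholine would remove the allyl group, and the β-keto acid would decarboxylate to the saturated cis-decalone F3, the same ketone as in the first fallback. Bromination at the more substituted α-carbon C7 (PhNMe3Br3, THF, 0 °C) would give bromoketone F5. Dehydrobromination (Li2CO3, LiBr, DMF, 120 °C) is an elimination governed by the anti-periplanar ring hydrogen on C6 and not by a palladium hydride, and would come back to the route at 22.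

3. Step 19. Acylation of the hindered C3 alcohol may be slow, and the angeloyl unit may isomerise from Z to E (tiglate). The fallback sets out from 25. Esterification with 2-[bis(2,2,2-trifluoroethoxy)phosphoryl]propanoic acid (EDC, DMAP, CH2Cl2) would give phosphonate ester F6. Still–Gennari olefination with acetaldehyde (KHMDS, one equivalent, 18-crown-6, THF, −78 °C) would build the (Z)-alkene on the ester and come back to the route at 26.

Further compounds
F1 | step 13 | (4R)-5-[(tert-butyldimethylsilyl)oxy]-1-[(1R,3R,4S)-4-[(tert-butyldimethylsilyl)oxy]-3-methyl-2-methylidenecyclohexyl]-4-methyl-3-methylidenepentan-2-ol (C8 epimers) | CC(C)(C)[Si](C)(C)O[C@H]1CC[C@H](CC(O)C(=C)[C@@H](C)CO[Si](C)(C)C(C)(C)C)C(=C)[C@H]1C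
F2 | step 13 | (4R)-5-[(tert-butyldimethylsilyl)oxy]-1-[(1R,3R,4S)-4-[(tert-butyldimethylsilyl)oxy]-3-methyl-2-methylidenecyclohexyl]-4-methyl-3-methylidenepentan-2-one | CC(C)(C)[Si](C)(C)O[C@H]1CC[C@H](CC(=O)C(=C)[C@@H](C)CO[Si](C)(C)C(C)(C)C)C(=C)[C@H]1C
F3 | step 13 | 3,12-bis(TBS-oxy)-cis-eremophilan-8-one (C3, C4, C5, C10, C11 as in 26; C7 epimers) | CC(C)(C)[Si](C)(C)O[C@H]1CC[C@@H]2CC(=O)C([C@@H](C)CO[Si](C)(C)C(C)(C)C)C[C@]2(C)[C@H]1C
F4 | step 13 | 8-(trimethylsilyloxy)-3,12-bis(TBS-oxy)-cis-eremophil-7-ene (silyl enol ether of F3) | CC(C)(C)[Si](C)(C)O[C@H]1CC[C@@H]2CC(O[Si](C)(C)C)=C([C@@H](C)CO[Si](C)(C)C(C)(C)C)C[C@]2(C)[C@H]1C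
F5 | step 15 | 7-bromo-3,12-bis(TBS-oxy)-cis-eremophilan-8-one | CC(C)(C)[Si](C)(C)O[C@H]1CC[C@@H]2CC(=O)C(Br)([C@@H](C)CO[Si](C)(C)C(C)(C)C)C[C@]2(C)[C@H]1C
F6 | step 19 | 3-O-{2-[bis(2,2,2-trifluoroethoxy)phosphoryl]propanoyl} ester of 25 | CC(C(=O)O[C@H]1CC[C@@H]2CC(=O)C([C@@H](C)C(=O)OC)=C[C@]2(C)[C@H]1C)P(=O)(OCC(F)(F)F)OCC(F)(F)F
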